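**Retrosynthetic overview**

1. Feature: ring A (C4a–C8a) carries three adjacent oxygens, O4 on C4a, O1 on C8a and OMe on C8, with the C6 side chain para to C8a. This is the pattern of a 5-substituted cyclohexane-1,3-dione oxidised at C2. C3 is benzylic to ring C and para to its C4' oxygen, so the C3–O bond can ionise.
2. The enal is traced back to a C6 methyl ester (reduction, benzylic oxidation, Wittig with Ph3P=CHCHO). The C8 methoxy arene is traced back to a C8 ketone in a non-aromatic ring A (dehydrogenation, then O-methylation).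
3. Ring B (the dioxine) is disconnected by a carbene three-atom insertion: bonds C8a–O1 and O4–C3, from 2-diazo-1,3-dione 7 and trans-epoxide 5.
4. Epoxide 5 comes from Sharpless epoxidation of the cinnamyl alcohol made from sinapic acid; 7 comes from diazo transfer to dione 6.
5. Ring order: ring C and the carbocycle of ring A are bought, ring B is closed in step 6, ring A is aromatised in step 7.

Key step: step 6

Assumption: sinapic acid (1) and methyl 3,5-dioxocyclohexane-1-carboxylate (6) are taken as purchasable; locants are those of 1,4-benzodioxine (O1, C2 bearing the CH2O group, C3 bearing the aryl group, O4, C4a, C5 to C8, C8a).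

**Route**

Step 1
Reactants: 1 sinapic acid
Product: 2 benzyl (E)-3-[4-(benzyloxy)-3,5-dimethoxyphenyl]prop-2-enoate
Conditions: BnBr (2.5 equiv), K2CO3, DMF, 60 °C
Reagents that add atoms: benzyl bromide, BrCc1ccccc1
Why: Williamson O-alkylation of the phenoxide and SN2 alkylation of the carboxylate by the same benzyl halide protects both acidic sites in one operation and leaves the E alkene untouched.

Step 2
Reactants: 2 benzyl (E)-3-[4-(benzyloxy)-3,5-dimethoxyphenyl]prop-2-enoate
Product: 3 (E)-3-[4-(benzyloxy)-3,5-dimethoxyphenyl]prop-2-en-1-ol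
Conditions: i-Bu2AlH (2.5 equiv), CH2Cl2, −78 to 0 °C; Rochelle salt work-up
Reagents that add atoms: none
Why: 1,2-reduction of an α,β-unsaturated ester by i-Bu2AlH should give the allylic alcohol without touching the alkene, and benzyl alcohol is removed by chromatography.

Step 3
Reactants: 3 (E)-3-[4-(benzyloxy)-3,5-dimethoxyphenyl]prop-2-en-1-ol
Product: 4 [(2S,3S)-3-[4-(benzyloxy)-3,5-dimethoxyphenyl]oxiran-2-yl]methanol
Conditions: Ti(Oi-Pr)4 (10 mol %), L-(+)-diisopropyl tartrate (12 mol %), t-BuOOH, 4 Å molecular sieves, CH2Cl2, −20 °C; basic work-up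
Reagents that add atoms: tert-butyl hydroperoxide, CC(C)(C)OO
Why: Katsuki–Sharpless asymmetric epoxidation of an E-cinnamyl alcohol, in which the L-(+)-tartrate titanium complex delivers oxygen to the face that gives the (2S,3S)-epoxy alcohol and so sets both stereocentres; the two meta methoxy groups and the twisted para benzyloxy group keep the aryl epoxide stable enough for a non-acidic work-up.

Step 4
Reactants: 4 [(2S,3S)-3-[4-(benzyloxy)-3,5-dimethoxyphenyl]oxiran-2-yl]methanol
Product: 5 (2S,3S)-2-[4-(benzyloxy)-3,5-dimethoxyphenyl]-3-[(benzyloxy)methyl]oxirane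
Conditions: NaH, BnBr, n-Bu4NI (cat.), THF, 0 °C
Reagents that add atoms: benzyl bromide, BrCc1ccccc1
Why: Williamson benzylation of the primary alkoxide, fast at 0 °C with iodide catalysis so that it outruns Payne rearrangement, removes the O–H bond that would otherwise trap the carbene in step 6.

Step 5
Reactants: 6 methyl 3,5-dioxocyclohexane-1-carboxylate
Product: 7 methyl 4-diazo-3,5-dioxocyclohexane-1-carboxylate
Conditions: 4-acetamidobenzenesulfonyl azide, Et3N, MeCN, 0 °C to rt
Reagents that add atoms: 4-acetamidobenzenesulfonyl azide, CC(=O)Nc1ccc(cc1)S(=O)(=O)N=[N+]=[N-]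
Why: Regitz diazo transfer to the acidic C2 methylene of a cyclic 1,3-dione is reliable under amine base and the sulfonamide by-product is removed by filtration and chromatography.

Step 6
Reactants: 5 (2S,3S)-2-[4-(benzyloxy)-3,5-dimethoxyphenyl]-3-[(benzyloxy)methyl]oxirane; 7 methyl 4-diazo-3,5-dioxocyclohexane-1-carboxylate
Product: 8 methyl (2S,3S)-3-[4-(benzyloxy)-3,5-dimethoxyphenyl]-2-[(benzyloxy)methyl]-8-oxo-2,3,5,6,7,8-hexahydro-1,4-benzodioxine-6-carboxylate (mixture at C6)
Conditions: [CpRu(MeCN)3]PF6 (5 mol %), 1,10-phenanthroline (5 mol %), CH2Cl2, 60 °C, sealed vessel; 7 (2 equiv) added in portions to 5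
Reagents that add atoms: none
Why: Proposed new method: the ruthenium complex should take N2 from 7 to give an electrophilic carbene, the epoxide oxygen of 5 adds to the carbene carbon (bond C8a–O1) to give an oxonium ylide, the benzylic C3–O bond then ionises with help from the 4-benzyloxy-3,5-dimethoxyphenyl group, and an oxygen of the dione enolate collapses on C3 (bond O4–C3). The closest known reaction type is the [CpRu]-catalysed three-atom insertion of acyclic α-diazo-β-ketoesters into epoxides to give 2,3-dihydro-1,4-dioxins, which runs through such an ionised intermediate; what is new is the cyclic 2-diazo-1,3-diketone combined with a 2,3-disubstituted aryl epoxide. Ring B closes by O-attack of the enolate on the benzylic cation, a 6-(enolendo)-exo-trig closure, so the disfavoured concerted 6-endo-tet displacement is not needed. C2 keeps the configuration set in step 3 because its C–O bond is never broken, and C3 should be re-formed with retention because the enolate oxygen closes inside the contact ion pair on the face the epoxide oxygen has just left, which is also the diequatorial trans arrangement. The step needs cleavage of the C3–O and not the C2–O bond, which benzylic stabilisation secures, and it needs the carbene to choose the epoxide oxygen over the ether oxygens, which the strain-releasing and irreversible ring opening secures. Because 7 has a mirror plane through C2 and C5 of the dione, either carbonyl oxygen gives the same constitution, so O4 ends on C4a and the spectator carbonyl becomes C8.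

Step 7
Reactants: 8 methyl (2S,3S)-3-[4-(benzyloxy)-3,5-dimethoxyphenyl]-2-[(benzyloxy)methyl]-8-oxo-2,3,5,6,7,8-hexahydro-1,4-benzodioxine-6-carboxylate
Product: 11 methyl (2S,3S)-3-[4-(benzyloxy)-3,5-dimethoxyphenyl]-2-[(benzyloxy)methyl]-8-hydroxy-2,3-dihydro-1,4-benzodioxine-6-carboxylate, via trimethylsilyl dienol ether 9 (not isolated), via cross-conjugated dienone 10 (not isolated)
Conditions: LiN(i-Pr)2, Me3SiCl, THF, −78 °C; then Pd(OAc)2 (1.1 equiv), MeCN, rt
Reagents that add atoms: none
Why: Saegusa–Ito oxidation: kinetic enolisation at C7 and silylation give 9, Pd(OAc)2 forms the C7 palladium enolate and β-hydride elimination of the C6–H gives the C6=C7 enone 10, whose C5 methylene tautomerises irreversibly to the phenol; the base-then-neutral sequence spares the ionisable C3–O4 bond that iodine in hot acidic methanol would endanger, and the C6 mixture disappears.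

Step 8
Reactants: 11 methyl (2S,3S)-3-[4-(benzyloxy)-3,5-dimethoxyphenyl]-2-[(benzyloxy)methyl]-8-hydroxy-2,3-dihydro-1,4-benzodioxine-6-carboxylate
Product: 12 methyl (2S,3S)-3-[4-(benzyloxy)-3,5-dimethoxyphenyl]-2-[(benzyloxy)methyl]-8-methoxy-2,3-dihydro-1,4-benzodioxine-6-carboxylate
Conditions: MeI, K2CO3, acetone, 50 °C
Reagents that add atoms: iodomethane, CI
Why: Williamson methylation of the only free phenol installs the C8 methoxy group under conditions to which the ester, the benzyl ethers and ring B are inert.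

Step 9
Reactants: 12 methyl (2S,3S)-3-[4-(benzyloxy)-3,5-dimethoxyphenyl]-2-[(benzyloxy)methyl]-8-methoxy-2,3-dihydro-1,4-benzodioxine-6-carboxylate
Product: 13 methyl (2S,3S)-3-(4-hydroxy-3,5-dimethoxyphenyl)-2-(hydroxymethyl)-8-methoxy-2,3-dihydro-1,4-benzodioxine-6-carboxylate
Conditions: H2 (1 atm), Pd/C (10 %), EtOAc/MeOH, rt
Reagents that add atoms: none
Why: Catalytic hydrogenolysis should cleave both O-benzyl groups while the ring-held secondary benzylic C3–O4 ether (as in flavan-type substrates that are debenzylated this way) and the ester persist, and doing it before the enal exists avoids reduction of a conjugated alkene.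

Step 10
Reactants: 13 methyl (2S,3S)-3-(4-hydroxy-3,5-dimethoxyphenyl)-2-(hydroxymethyl)-8-methoxy-2,3-dihydro-1,4-benzodioxine-6-carboxylate
Product: 14 4-[(2S,3S)-7-(hydroxymethyl)-3-(hydroxymethyl)-5-methoxy-2,3-dihydro-1,4-benzodioxin-2-yl]-2,6-dimethoxyphenol (the C6 ester of 13 reduced to CH2OH)
Conditions: LiAlH4 (4 equiv), THF, 0 °C to rt; Rochelle salt work-up
Reagents that add atoms: none
Why: Hydride reduction of the aryl ester to the benzylic alcohol, in which the phenol and the primary alcohol are only deprotonated and consume extra hydride.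

Step 11
Reactants: 14 the triol with CH2OH at C6
Product: 15 (2S,3S)-3-(4-hydroxy-3,5-dimethoxyphenyl)-2-(hydroxymethyl)-8-methoxy-2,3-dihydro-1,4-benzodioxine-6-carbaldehyde
Conditions: activated MnO2 (excess), acetone, rt
Reagents that add atoms: none
Why: MnO2 oxidises the electron-rich benzylic alcohol on ring A to the aldehyde far faster than the aliphatic C2 hydroxymethyl group and does not over-oxidise.

Step 12
Reactants: 15 (2S,3S)-3-(4-hydroxy-3,5-dimethoxyphenyl)-2-(hydroxymethyl)-8-methoxy-2,3-dihydro-1,4-benzodioxine-6-carbaldehyde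
Product: 16 bilagrewin, (E)-3-[(2S,3S)-3-(4-hydroxy-3,5-dimethoxyphenyl)-2-(hydroxymethyl)-8-methoxy-2,3-dihydro-1,4-benzodioxin-6-yl]prop-2-enal
Conditions: Ph3P=CHCHO (1.3 equiv), THF/toluene, 70 °C
Reagents that add atoms: (triphenylphosphoranylidene)acetaldehyde, O=CC=P(c1ccccc1)(c1ccccc1)c1ccccc1
Why: Wittig olefination with the stabilised formyl ylide should give the E-enal and the ylide is too weakly basic to be quenched by the free phenol or alcohol.

**Compound list**

1 | sinapic acid, (E)-3-(4-hydroxy-3,5-dimethoxyphenyl)prop-2-enoic acid | COc1cc(/C=C/C(=O)O)cc(OC)c1O | starting material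
2 | benzyl (E)-3-[4-(benzyloxy)-3,5-dimethoxyphenyl]prop-2-enoate | COc1cc(/C=C/C(=O)OCc2ccccc2)cc(OC)c1OCc1ccccc1 | intermediate
3 | (E)-3-[4-(benzyloxy)-3,5-dimethoxyphenyl]prop-2-en-1-ol | COc1cc(/C=C/CO)cc(OC)c1OCc1ccccc1 | intermediate
4 | [(2S,3S)-3-[4-(benzyloxy)-3,5-dimethoxyphenyl]oxiran-2-yl]methanol | COc1cc([C@@H]2O[C@H]2CO)cc(OC)c1OCc1ccccc1 | intermediate
5 | (2S,3S)-2-[4-(benzyloxy)-3,5-dimethoxyphenyl]-3-[(benzyloxy)methyl]oxirane | COc1cc([C@@H]2O[C@H]2COCc3ccccc3)cc(OC)c1OCc4ccccc4 | intermediate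
6 | methyl 3,5-dioxocyclohexane-1-carboxylate | COC(=O)C1CC(=O)CC(=O)C1 | starting material
7 | methyl 4-diazo-3,5-dioxocyclohexane-1-carboxylate | COC(=O)C1CC(=O)C(=[N+]=[N-])C(=O)C1 | intermediate
8 | methyl (2S,3S)-3-[4-(benzyloxy)-3,5-dimethoxyphenyl]-2-[(benzyloxy)methyl]-8-oxo-2,3,5,6,7,8-hexahydro-1,4-benzodioxine-6-carboxylate, mixture at C6 | COc1cc([C@@H]2OC3=C(O[C@H]2COCc4ccccc4)C(=O)CC(C(=O)OC)C3)cc(OC)c1OCc5ccccc5 | intermediate
9 | trimethylsilyl dienol ether of 8 (C8 silyloxy, C7=C8 and C4a=C8a double bonds), not isolated | COc1cc([C@@H]2OC3=C(O[C@H]2COCc4ccccc4)C(O[Si](C)(C)C)=CC(C(=O)OC)C3)cc(OC)c1OCc5ccccc5 | intermediate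
10 | cross-conjugated dienone (C8 ketone, C6=C7 and C4a=C8a double bonds, C5 methylene), not isolated | COc1cc([C@@H]2OC3=C(O[C@H]2COCc4ccccc4)C(=O)C=C(C(=O)OC)C3)cc(OC)c1OCc5ccccc5 | intermediate
11 | methyl (2S,3S)-3-[4-(benzyloxy)-3,5-dimethoxyphenyl]-2-[(benzyloxy)methyl]-8-hydroxy-2,3-dihydro-1,4-benzodioxine-6-carboxylate | COc1cc([C@@H]2Oc3cc(C(=O)OC)cc(O)c3O[C@H]2COCc4ccccc4)cc(OC)c1OCc5ccccc5 | intermediate
12 | methyl (2S,3S)-3-[4-(benzyloxy)-3,5-dimethoxyphenyl]-2-[(benzyloxy)methyl]-8-methoxy-2,3-dihydro-1,4-benzodioxine-6-carboxylate | COc1cc([C@@H]2Oc3cc(C(=O)OC)cc(OC)c3O[C@H]2COCc4ccccc4)cc(OC)c1OCc5ccccc5 | intermediate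
13 | methyl (2S,3S)-3-(4-hydroxy-3,5-dimethoxyphenyl)-2-(hydroxymethyl)-8-methoxy-2,3-dihydro-1,4-benzodioxine-6-carboxylate | COc1cc([C@@H]2Oc3cc(C(=O)OC)cc(OC)c3O[C@H]2CO)cc(OC)c1O | intermediate
14 | triol: 13 with the C6 ester reduced to CH2OH | COc1cc([C@@H]2Oc3cc(CO)cc(OC)c3O[C@H]2CO)cc(OC)c1O | intermediate
15 | (2S,3S)-3-(4-hydroxy-3,5-dimethoxyphenyl)-2-(hydroxymethyl)-8-methoxy-2,3-dihydro-1,4-benzodioxine-6-carbaldehyde | COc1cc([C@@H]2Oc3cc(C=O)cc(OC)c3O[C@H]2CO)cc(OC)c1O | intermediate
16 | bilagrewin | COc1cc([C@@H]2Oc3cc(/C=C/C=O)cc(OC)c3O[C@H]2CO)cc(OC)c1O | target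

**Step count**

Total: 12 steps. Longest linear sequence: 11 steps (steps 1–4 and 6–12, from sinapic acid).

**Steps most likely to fail**

Step 6. The carbene may be consumed by other paths: oxygen-atom abstraction from the epoxide to give the alkene, ylide formation at a benzyl ether oxygen, or a 1,2-hydride shift in the opened cation. The Lewis-acidic metal may also isomerise the electron-rich epoxide, and the trans selectivity may erode if the benzylic cation leaves the ion pair. The fallback builds ring B on an aromatic ring A by two known SN2 events; it sets out from 3 and comes back at 12.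
- Sharpless epoxidation of 3 with D-(−)-diisopropyl tartrate should give the enantiomeric epoxy alcohol [(2R,3R)-3-[4-(benzyloxy)-3,5-dimethoxyphenyl]oxiran-2-yl]methanol F1.
- NaH and BnBr convert it into (2R,3R)-2-[4-(benzyloxy)-3,5-dimethoxyphenyl]-3-[(benzyloxy)methyl]oxirane F2.
- Purchased methyl 3,4-dihydroxy-5-methoxybenzoate F3 is allylated at its more acidic 4-hydroxyl (allyl bromide, KHCO3, DMF) to methyl 4-(allyloxy)-3-hydroxy-5-methoxybenzoate F4.
- The phenoxide of F4 (Cs2CO3, DMF, 80 °C) opens F2 at the benzylic carbon with inversion, as phenoxides do with 3-aryl glycidyl derivatives. This gives methyl 4-(allyloxy)-3-{[(1S,2R)-3-(benzyloxy)-1-[4-(benzyloxy)-3,5-dimethoxyphenyl]-2-hydroxypropyl]oxy}-5-methoxybenzoate F5.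
- Pd(PPh3)4 with morpholine removes the allyl group to give the phenol methyl 3-{[(1S,2R)-3-(benzyloxy)-1-[4-(benzyloxy)-3,5-dimethoxyphenyl]-2-hydroxypropyl]oxy}-4-hydroxy-5-methoxybenzoate F6.
- Intramolecular Mitsunobu etherification (PPh3, diisopropyl azodicarboxylate, THF) closes O1–C2 with inversion at the carbinol carbon and gives 12. The two inversions on the (2R,3R) epoxide deliver the (2S,3S) benzodioxine.

Step 7. Enolisation may be incomplete or go to the wrong site, the silyl dienol ether may hydrolyse, or the palladium enolate may be protonated back to 8 before β-hydride elimination at the tertiary C6–H. The fallback replaces the palladium-mediated dehydrogenation by a selenoxide syn-elimination; it sets out from 8 and comes back at 11. LiN(i-Pr)2 then PhSeBr in THF at −78 °C should give the α-selanyl ketone methyl (2S,3S)-3-[4-(benzyloxy)-3,5-dimethoxyphenyl]-2-[(benzyloxy)methyl]-8-oxo-7-(phenylselanyl)-2,3,5,6,7,8-hexahydro-1,4-benzodioxine-6-carboxylate F7. H2O2 with pyridine in CH2Cl2 at 0 °C oxidises it to the selenoxide, which eliminates towards C6–H to the dienone 10, and this tautomerises to 11.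

Step 12. The product enal may be homologated a second time by the same ylide, and the electron-rich aldehyde may react slowly. The fallback uses a masked two-carbon ylide; it sets out from 15 and comes back at 16. Wittig reaction of 15 with (1,3-dioxolan-2-ylmethyl)triphenylphosphonium bromide and excess t-BuOK in THF should give the vinyl dioxolane 4-[(2S,3S)-7-[2-(1,3-dioxolan-2-yl)ethenyl]-3-(hydroxymethyl)-5-methoxy-2,3-dihydro-1,4-benzodioxin-2-yl]-2,6-dimethoxyphenol F8 as an E/Z mixture, which cannot react further with the ylide. Dilute aqueous HCl in THF then hydrolyses the acetal and equilibrates the enal to the E isomer 16.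

**Further compounds**

F1 | step 6 | [(2R,3R)-3-[4-(benzyloxy)-3,5-dimethoxyphenyl]oxiran-2-yl]methanol | COc1cc([C@H]2O[C@@H]2CO)cc(OC)c1OCc1ccccc1
F2 | step 6 | (2R,3R)-2-[4-(benzyloxy)-3,5-dimethoxyphenyl]-3-[(benzyloxy)methyl]oxirane | COc1cc([C@H]2O[C@@H]2COCc3ccccc3)cc(OC)c1OCc4ccccc4
F3 | step 6 | methyl 3,4-dihydroxy-5-methoxybenzoate (purchased) | COC(=O)c1cc(O)c(O)c(OC)c1
F4 | step 6 | methyl 4-(allyloxy)-3-hydroxy-5-methoxybenzoate | COC(=O)c1cc(O)c(OCC=C)c(OC)c1
F5 | step 6 | methyl 4-(allyloxy)-3-{[(1S,2R)-3-(benzyloxy)-1-[4-(benzyloxy)-3,5-dimethoxyphenyl]-2-hydroxypropyl]oxy}-5-methoxybenzoate | COc1cc([C@H](Oc2cc(C(=O)OC)cc(OC)c2OCC=C)[C@H](O)COCc2ccccc2)cc(OC)c1OCc1ccccc1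
F6 | step 6 | methyl 3-{[(1S,2R)-3-(benzyloxy)-1-[4-(benzyloxy)-3,5-dimethoxyphenyl]-2-hydroxypropyl]oxy}-4-hydroxy-5-methoxybenzoate | COc1cc([C@H](Oc2cc(C(=O)OC)cc(OC)c2O)[C@H](O)COCc2ccccc2)cc(OC)c1OCc1ccccc1
F7 | step 7 | methyl (2S,3S)-3-[4-(benzyloxy)-3,5-dimethoxyphenyl]-2-[(benzyloxy)methyl]-8-oxo-7-(phenylselanyl)-2,3,5,6,7,8-hexahydro-1,4-benzodioxine-6-carboxylate | COc1cc([C@@H]2OC3=C(O[C@H]2COCc4ccccc4)C(=O)C([Se]c6ccccc6)C(C(=O)OC)C3)cc(OC)c1OCc5ccccc5
F8 | step 12 | 4-[(2S,3S)-7-[2-(1,3-dioxolan-2-yl)ethenyl]-3-(hydroxymethyl)-5-methoxy-2,3-dihydro-1,4-benzodioxin-2-yl]-2,6-dimethoxyphenol, E/Z mixture | COc1cc([C@@H]2Oc3cc(C=CC4OCCO4)cc(OC)c3O[C@H]2CO)cc(OC)c1O
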